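**Plan**
- Retrosynthesis: after removal of the four masks (two dioxolanes, benzyl ether, benzyl ester), ring B is cut at B1–B2 and B5–B6. This leaves a 4-substituted but-2-ynoate (B1 and B6) and a 1,1-dimethoxybutadiene (B2 to B5) whose 3-aroyloxy group is the complete ring A.
- Enabling feature: ring B carries the carboxyl at B1, methoxy at B2, the depside oxygen at B4 and the 2-oxoheptyl arm at B6, with hydrogen at B3 and B5. A 1,1-dimethoxy-3-oxybutadiene and a 2-alkynoate give exactly this pattern once the adduct loses methanol.
- Further cuts: the enol ester C–O bond (acyl fluoride plus silyl dienol ether), the alkyne–carboxyl bond, the benzylic C–C bond of the ring A arm (lateral lithiation of an orsellinate) and the propargyl–carbinol bond (hexanal plus propargyl bromide).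
- Forward: ring A is bought as methyl orsellinate and taken to the acyl fluoride, then joined to the diene by O-acylation. Ring B, the only ring made, is formed last by Diels–Alder reaction and aromatisation with the depside ester already in place; two deprotections finish the route.
- Stereochemistry: the target has no stereocentre; the one carbinol centre made on the way is racemic and is oxidised away.

Key step: step 15

Remark: the ortho-(2-oxoheptyl)benzoic acid unit is treated throughout as the open keto acid drawn for the target; its lactol ring-chain tautomer is not counted as a separate compound.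

**Route**

Step 1
Reactants: 1 methyl orsellinate (methyl 2,4-dihydroxy-6-methylbenzoate)
Product: 2 methyl 2-hydroxy-4-methoxy-6-methylbenzoate
Conditions: MeI (1.1 equiv), K2CO3 (1.1 equiv), acetone, reflux
Reagents that add atoms: iodomethane, CI
Why: The 2-hydroxyl is tied up in a hydrogen bond to the ester carbonyl, so Williamson methylation with one equivalent of iodomethane should take the more acidic, unhindered 4-hydroxyl selectively.

Step 2
Reactants: 2 methyl 2-hydroxy-4-methoxy-6-methylbenzoate
Product: 3 methyl 2-(benzyloxy)-4-methoxy-6-methylbenzoate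
Conditions: BnBr, K2CO3, DMF, 70 °C
Reagents that add atoms: benzyl bromide, BrCc1ccccc1
Why: Williamson benzylation of the chelated phenol proceeds in DMF with heating, and the benzyl ether tolerates the later base, organolithium, fluoride and acid steps before leaving by hydrogenolysis.

Step 3
Reactants: 4 hexanoyl chloride
Product: 5 N-methoxy-N-methylhexanamide
Conditions: MeNHOMe·HCl, pyridine, CH2Cl2, 0 °C to rt
Reagents that add atoms: N,O-dimethylhydroxylamine hydrochloride, CNOC.Cl
Why: N-Acylation of the hydroxylamine by the acid chloride gives the Weinreb amide, an acyl donor that stops at the ketone stage.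

Step 4
Reactants: 3 methyl 2-(benzyloxy)-4-methoxy-6-methylbenzoate; 5 N-methoxy-N-methylhexanamide
Product: 8 methyl 2-(benzyloxy)-4-methoxy-6-(2-oxoheptyl)benzoate, via laterally lithiated toluate 6 (not isolated), via lithium hemiaminal alkoxide 7 (not isolated)
Conditions: LiN(iPr)2 (1.3 equiv), THF, −78 °C; 5, −78 °C; AcOH, −78 °C
Reagents that add atoms: none
Why: Lateral lithiation of the ortho-toluate is directed by the ester, whose two ortho substituents suppress self-condensation, and Weinreb acylation of the benzylic anion gives a chelated tetrahedral adduct that releases the ketone only on the cold acidic quench, which avoids over-addition and isocoumarin formation.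

Step 5
Reactants: 8 methyl 2-(benzyloxy)-4-methoxy-6-(2-oxoheptyl)benzoate
Product: 9 methyl 2-(benzyloxy)-4-methoxy-6-[(2-pentyl-1,3-dioxolan-2-yl)methyl]benzoate
Conditions: Me3SiOCH2CH2OSiMe3 (2 equiv), Me3SiOTf (5 mol %), CH2Cl2, −78 to −20 °C; pyridine quench
Reagents that add atoms: 1,2-bis(trimethylsilyloxy)ethane, C[Si](C)(C)OCCO[Si](C)(C)C
Why: Silyl-transfer ketalisation converts the dialkyl ketone into the dioxolane under aprotic, low-temperature conditions that should not trigger enol-lactonisation onto the neighbouring ester.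

Step 6
Reactants: 9 methyl 2-(benzyloxy)-4-methoxy-6-[(2-pentyl-1,3-dioxolan-2-yl)methyl]benzoate
Product: 11 2-(benzyloxy)-4-methoxy-6-[(2-pentyl-1,3-dioxolan-2-yl)methyl]benzoic acid, via potassium carboxylate 10 (not isolated)
Conditions: KOH, DMSO/H2O (4:1), 90 °C; then 0 °C, aq. citric acid to pH 5
Reagents that add atoms: potassium hydroxide, [K+].[OH-]
Why: Poorly solvated hydroxide in aqueous DMSO saponifies the doubly ortho-substituted methyl benzoate while the dioxolane and benzyl ether are inert to base, and cold acidification only to pH 5 keeps the ketal.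

Step 7
Reactants: 11 2-(benzyloxy)-4-methoxy-6-[(2-pentyl-1,3-dioxolan-2-yl)methyl]benzoic acid
Product: 12 2-(benzyloxy)-4-methoxy-6-[(2-pentyl-1,3-dioxolan-2-yl)methyl]benzoyl fluoride
Conditions: cyanuric fluoride, pyridine, CH2Cl2, −10 °C to rt
Reagents that add atoms: cyanuric fluoride (2,4,6-trifluoro-1,3,5-triazine), Fc1nc(F)nc(F)n1
Why: Deoxyfluorination of the acid with cyanuric fluoride under pyridine buffering spares the dioxolane and gives a compact, storable acyl fluoride suited to a hindered 2,6-disubstituted benzoyl transfer.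

Step 8
Reactants: 13 1,1-dimethoxyethene; 14 acetyl chloride
Product: 15 4,4-dimethoxybut-3-en-2-one
Conditions: 14 added to 13 (2.2 equiv), Et2O, 0 °C to rt; distillation
Reagents that add atoms: none
Why: C-Acylation of the electron-rich ketene acetal gives a dimethoxycarbenium chloride that is deprotonated by the second equivalent of ketene acetal (which ends as methyl acetate and chloromethane), leaving the push–pull acylketene acetal.

Step 9
Reactants: 15 4,4-dimethoxybut-3-en-2-one
Product: 16 (4,4-dimethoxybuta-1,3-dien-2-yl)oxy-trimethylsilane (1,1-dimethoxy-3-trimethylsilyloxybuta-1,3-diene)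
Conditions: Me3SiCl, Et3N, ZnCl2 (cat.), PhH, 40 °C; distillation
Reagents that add atoms: chlorotrimethylsilane, C[Si](C)(C)Cl
Why: Soft enolisation of the methyl ketone, the only enolisable position, followed by O-silylation gives the cross-conjugated 2-silyloxydiene, a distillable ketene-acetal diene.

Step 10
Reactants: 16 (4,4-dimethoxybuta-1,3-dien-2-yl)oxy-trimethylsilane; 12 2-(benzyloxy)-4-methoxy-6-[(2-pentyl-1,3-dioxolan-2-yl)methyl]benzoyl fluoride
Product: 18 4,4-dimethoxybuta-1,3-dien-2-yl 2-(benzyloxy)-4-methoxy-6-[(2-pentyl-1,3-dioxolan-2-yl)methyl]benzoate, via potassium dienolate 17 (not isolated)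
Conditions: KF (10 mol %), 18-crown-6 (10 mol %), THF, rt; volatiles removed, short plug of Et3N-deactivated alumina, used at once
Reagents that add atoms: none
Why: Fluoride-catalysed O-acylation of a silyl enol ether: fluoride strips the silyl group to a crown-separated dienolate that attacks the hard acyl fluoride on oxygen and releases fluoride to carry the chain, and the neutral, water-free conditions with volatile Me3SiF suit the acid-labile ketene acetal.

Step 11
Reactants: 19 hexanal; 20 propargyl bromide
Product: 22 non-1-yn-4-ol (racemic), via allenylzinc bromide 21 (not isolated)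
Conditions: Zn dust, THF/sat. aq. NH4Cl, 0 °C to rt
Reagents that add atoms: none
Why: Barbier propargylation: the allenylzinc bromide formed in the flask adds to the aldehyde with allenyl-to-propargyl transposition to give the homopropargylic alcohol, racemic at a centre that the next step removes.

Step 12
Reactants: 22 non-1-yn-4-ol (racemic)
Product: 23 non-1-yn-4-one
Conditions: CrO3, H2SO4, acetone, 0 °C
Reagents that add atoms: none
Why: Jones oxidation of the secondary alcohol runs under acidic conditions, which, unlike basic ones, should not isomerise the β,γ-alkynyl ketone to the allenyl ketone.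

Step 13
Reactants: 23 non-1-yn-4-one
Product: 24 2-pentyl-2-(prop-2-yn-1-yl)-1,3-dioxolane
Conditions: Me3SiOCH2CH2OSiMe3, Me3SiOTf (5 mol %), CH2Cl2, −78 to −20 °C; pyridine quench
Reagents that add atoms: 1,2-bis(trimethylsilyloxy)ethane, C[Si](C)(C)OCCO[Si](C)(C)C
Why: The same aprotic silyl-transfer ketalisation masks the ketone and removes the acidity of the propargylic methylene before any base is used.

Step 14
Reactants: 24 2-pentyl-2-(prop-2-yn-1-yl)-1,3-dioxolane; 25 benzyl chloroformate
Product: 27 benzyl 4-(2-pentyl-1,3-dioxolan-2-yl)but-2-ynoate, via lithium acetylide 26 (not isolated)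
Conditions: n-BuLi (1.0 equiv), THF, −78 °C; then added to 25 (1.2 equiv), −78 °C; cold NH4Cl quench
Reagents that add atoms: none
Why: C-Acylation of a lithium acetylide by a chloroformate is the standard route to 2-alkynoates, and inverse addition at low temperature keeps the product's γ-methylene from being deprotonated towards the allenoate.

Step 15
Reactants: 18 4,4-dimethoxybuta-1,3-dien-2-yl 2-(benzyloxy)-4-methoxy-6-[(2-pentyl-1,3-dioxolan-2-yl)methyl]benzoate; 27 benzyl 4-(2-pentyl-1,3-dioxolan-2-yl)but-2-ynoate
Product: 29 benzyl 4-{[2-(benzyloxy)-4-methoxy-6-[(2-pentyl-1,3-dioxolan-2-yl)methyl]benzoyl]oxy}-2-methoxy-6-[(2-pentyl-1,3-dioxolan-2-yl)methyl]benzoate, via cyclohexa-1,4-diene adduct 28 (not isolated)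
Conditions: 27 (2.5 equiv), PhMe (1 M), 120 °C, sealed tube; then PPTS (cat.), rt, if 28 persists
Reagents that add atoms: none
Why: Proposed new method: the ketene-acetal diene 18, whose HOMO is raised by the two methoxy groups and the acyloxy oxygen and has its largest coefficient at the CH2 terminus, should add to the ynoate 27 in an asynchronous normal-demand [4+2] cycloaddition, the CH2 terminus bonding to the alkyne β-carbon ahead of the bond between the acetal carbon and the α-carbon; the 6,6-dimethoxycyclohexa-1,4-diene 28 then loses methanol by 1,4-elimination (an acetal methoxy group and the ring hydrogen γ to the ester) to give the arene. The closest known reaction type is the Diels–Alder reaction and aromatisation of 1,1-dimethoxy-3-silyloxybutadienes with 2-alkynoates to 4-hydroxy-2-methoxybenzoates; here an aroyloxy group replaces the silyloxy group and lowers the diene HOMO, hence the higher temperature and the excess of dienophile. Ring B closes intermolecularly as a six-membered carbocycle through the two σ-bonds of the cycloaddition, B5–B6 leading and B1–B2 following. No stereocentre is created, since the acetal carbon and the ring CH2 of 28 are not stereogenic and both become aromatic carbons. The step needs regioselectivity, which the ketene acetal secures by concentrating nucleophilicity at the unsubstituted diene terminus, so that the ester lands next to the methoxy-bearing carbon and the ketal arm next to a ring CH. It also needs the enol ester and both dioxolanes to survive, which neutral aprotic heating should allow.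

Step 16
Reactants: 29 the protected depside of step 15
Product: 30 benzyl 4-{[2-(benzyloxy)-4-methoxy-6-(2-oxoheptyl)benzoyl]oxy}-2-methoxy-6-(2-oxoheptyl)benzoate
Conditions: 1 M aq. HCl, THF, rt
Reagents that add atoms: water, O
Why: Dioxolanes of dialkyl ketones hydrolyse in dilute aqueous acid at room temperature, where the benzyl ester, the benzyl ether and the hindered aryl benzoate link are expected to hold, and doing this before debenzylation keeps the ring B carboxyl masked while acid is present.

Step 17
Reactants: 30 benzyl 4-{[2-(benzyloxy)-4-methoxy-6-(2-oxoheptyl)benzoyl]oxy}-2-methoxy-6-(2-oxoheptyl)benzoate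
Product: 31 4-{[2-hydroxy-4-methoxy-6-(2-oxoheptyl)benzoyl]oxy}-2-methoxy-6-(2-oxoheptyl)benzoic acid (target)
Conditions: H2 (1 atm), 10% Pd/C, EtOAc, rt
Reagents that add atoms: none
Why: Hydrogenolysis over palladium on carbon cleaves the benzyl ether and the benzyl ester under neutral conditions without reducing the dialkyl ketones or touching the depside ester, so the target is released without contact with acid or base.

**Compound list**
1 | methyl orsellinate (methyl 2,4-dihydroxy-6-methylbenzoate) | COC(=O)c1c(C)cc(O)cc1O | starting material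
2 | methyl 2-hydroxy-4-methoxy-6-methylbenzoate | COC(=O)c1c(C)cc(OC)cc1O | intermediate
3 | methyl 2-(benzyloxy)-4-methoxy-6-methylbenzoate | COC(=O)c1c(C)cc(OC)cc1OCc1ccccc1 | intermediate
4 | hexanoyl chloride | CCCCCC(=O)Cl | starting material
5 | N-methoxy-N-methylhexanamide | CCCCCC(=O)N(C)OC | intermediate
6 | laterally lithiated toluate (benzylic lithium derivative of 3) | [Li]Cc1cc(OC)cc(OCc2ccccc2)c1C(=O)OC | intermediate
7 | lithium hemiaminal alkoxide (tetrahedral adduct of 6 and 5, racemic) | CCCCCC(O[Li])(Cc1cc(OC)cc(OCc2ccccc2)c1C(=O)OC)N(C)OC | intermediate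
8 | methyl 2-(benzyloxy)-4-methoxy-6-(2-oxoheptyl)benzoate | CCCCCC(=O)Cc1cc(OC)cc(OCc2ccccc2)c1C(=O)OC | intermediate
9 | methyl 2-(benzyloxy)-4-methoxy-6-[(2-pentyl-1,3-dioxolan-2-yl)methyl]benzoate | CCCCCC1(Cc2cc(OC)cc(OCc3ccccc3)c2C(=O)OC)OCCO1 | intermediate
10 | potassium 2-(benzyloxy)-4-methoxy-6-[(2-pentyl-1,3-dioxolan-2-yl)methyl]benzoate | CCCCCC1(Cc2cc(OC)cc(OCc3ccccc3)c2C(=O)[O-])OCCO1.[K+] | intermediate
11 | 2-(benzyloxy)-4-methoxy-6-[(2-pentyl-1,3-dioxolan-2-yl)methyl]benzoic acid | CCCCCC1(Cc2cc(OC)cc(OCc3ccccc3)c2C(=O)O)OCCO1 | intermediate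
12 | 2-(benzyloxy)-4-methoxy-6-[(2-pentyl-1,3-dioxolan-2-yl)methyl]benzoyl fluoride | CCCCCC1(Cc2cc(OC)cc(OCc3ccccc3)c2C(=O)F)OCCO1 | intermediate
13 | 1,1-dimethoxyethene | C=C(OC)OC | starting material
14 | acetyl chloride | CC(=O)Cl | starting material
15 | 4,4-dimethoxybut-3-en-2-one | CC(=O)C=C(OC)OC | intermediate
16 | (4,4-dimethoxybuta-1,3-dien-2-yl)oxy-trimethylsilane | C=C(O[Si](C)(C)C)C=C(OC)OC | intermediate
17 | potassium 4,4-dimethoxybuta-1,3-dien-2-olate | C=C([O-])C=C(OC)OC.[K+] | intermediate
18 | 4,4-dimethoxybuta-1,3-dien-2-yl 2-(benzyloxy)-4-methoxy-6-[(2-pentyl-1,3-dioxolan-2-yl)methyl]benzoate | C=C(OC(=O)c1c(OCc2ccccc2)cc(OC)cc1CC1(CCCCC)OCCO1)C=C(OC)OC | intermediate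
19 | hexanal | CCCCCC=O | starting material
20 | propargyl bromide (3-bromoprop-1-yne) | C#CCBr | starting material
21 | allenylzinc bromide | C=C=C[Zn]Br | intermediate
22 | non-1-yn-4-ol (racemic) | CCCCCC(O)CC#C | intermediate
23 | non-1-yn-4-one | CCCCCC(=O)CC#C | intermediate
24 | 2-pentyl-2-(prop-2-yn-1-yl)-1,3-dioxolane | CCCCCC1(CC#C)OCCO1 | intermediate
25 | benzyl chloroformate | O=C(Cl)OCc1ccccc1 | starting material
26 | lithium acetylide of 24 | CCCCCC1(CC#C[Li])OCCO1 | intermediate
27 | benzyl 4-(2-pentyl-1,3-dioxolan-2-yl)but-2-ynoate | CCCCCC1(CC#CC(=O)OCc2ccccc2)OCCO1 | intermediate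
28 | benzyl 4-{[2-(benzyloxy)-4-methoxy-6-[(2-pentyl-1,3-dioxolan-2-yl)methyl]benzoyl]oxy}-6,6-dimethoxy-2-[(2-pentyl-1,3-dioxolan-2-yl)methyl]cyclohexa-1,4-diene-1-carboxylate | COC1(OC)C=C(OC(=O)c2c(OCc3ccccc3)cc(OC)cc2CC2(CCCCC)OCCO2)CC(CC2(CCCCC)OCCO2)=C1C(=O)OCc1ccccc1 | intermediate
29 | benzyl 4-{[2-(benzyloxy)-4-methoxy-6-[(2-pentyl-1,3-dioxolan-2-yl)methyl]benzoyl]oxy}-2-methoxy-6-[(2-pentyl-1,3-dioxolan-2-yl)methyl]benzoate | CCCCCC1(Cc2cc(OC)cc(OCc3ccccc3)c2C(=O)Oc2cc(CC3(CCCCC)OCCO3)c(C(=O)OCc3ccccc3)c(OC)c2)OCCO1 | intermediate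
30 | benzyl 4-{[2-(benzyloxy)-4-methoxy-6-(2-oxoheptyl)benzoyl]oxy}-2-methoxy-6-(2-oxoheptyl)benzoate | CCCCCC(=O)Cc1cc(OC)cc(OCc2ccccc2)c1C(=O)Oc1cc(CC(=O)CCCCC)c(C(=O)OCc2ccccc2)c(OC)c1 | intermediate
31 | 4-{[2-hydroxy-4-methoxy-6-(2-oxoheptyl)benzoyl]oxy}-2-methoxy-6-(2-oxoheptyl)benzoic acid | CCCCCC(=O)Cc1cc(OC)cc(O)c1C(=O)Oc1cc(CC(=O)CCCCC)c(C(=O)O)c(OC)c1 | target

**Step count and risks**

Total step count: 17. Longest linear sequence: 10 steps (steps 1, 2, 4, 5, 6, 7, 10, 15, 16, 17); steps 3, 8–9 and 11–14 are side branches.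

Steps most likely to fail:

1. Step 15. The acyloxy-substituted diene may cycloadd too slowly, so that thermal or moisture-induced breakdown of the ketene acetal, or propargyl-to-allenyl isomerisation of the ynoate, outruns ring formation. The fallback sets out from 16 and 27 and comes back at 29. Heating the silyloxy diene 16 with 27 in toluene at 110 °C, the known cycloaddition of this diene class, should give benzyl 6,6-dimethoxy-2-[(2-pentyl-1,3-dioxolan-2-yl)methyl]-4-(trimethylsilyloxy)cyclohexa-1,4-diene-1-carboxylate F1. This loses methanol to benzyl 2-methoxy-6-[(2-pentyl-1,3-dioxolan-2-yl)methyl]-4-(trimethylsilyloxy)benzoate F2. Stirring in methanol with a trace of K2CO3 should free benzyl 4-hydroxy-2-methoxy-6-[(2-pentyl-1,3-dioxolan-2-yl)methyl]benzoate F3. Acylation of the phenol F3 with acyl fluoride 12 (Et3N, cat. DMAP, CH2Cl2) should then give 29. The same two ring bonds are formed, but the depside ester is made after the ring instead of before it.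

2. Step 10. Acyl transfer to the hindered 2,6-disubstituted benzoyl fluoride may be slow, leaving desilylation without acylation, C-acylation at the dienolate carbon, or hydrolysis of the ketene acetal during handling. The fallback sets out from 11 and 15 and comes back at 18. Acid 11 would be converted with 1-chloro-N,N,2-trimethylprop-1-en-1-amine (CH2Cl2, 0 °C, neutral conditions) into 2-(benzyloxy)-4-methoxy-6-[(2-pentyl-1,3-dioxolan-2-yl)methyl]benzoyl chloride F4. Enone 15 would be deprotonated at its methyl group with KN(SiMe3)2 in THF at −78 °C to give the potassium dienolate 17 in stoichiometric amount. Addition of F4 to this hard potassium enolate should acylate it on oxygen and give 18.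

3. Step 16. Once the ketones are unmasked under acid, enol-lactonisation onto the neighbouring aryl ester or benzyl ester (isocoumarin formation with expulsion of the ring B phenol or benzyl alcohol) may compete and cleave the depside. The fallback sets out from 29 and comes back at 31. Hydrogenolysis of 29 first (H2, 10% Pd/C, EtOAc) should give 4-{[2-hydroxy-4-methoxy-6-[(2-pentyl-1,3-dioxolan-2-yl)methyl]benzoyl]oxy}-2-methoxy-6-[(2-pentyl-1,3-dioxolan-2-yl)methyl]benzoic acid F5. Both dioxolanes of F5 would then be exchanged into acetone under near-neutral transketalisation (PPTS cat., acetone, rt to 40 °C) to give 31 without aqueous mineral acid.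

**Further compounds**
F1 | step 15 | benzyl 6,6-dimethoxy-2-[(2-pentyl-1,3-dioxolan-2-yl)methyl]-4-(trimethylsilyloxy)cyclohexa-1,4-diene-1-carboxylate | COC1(OC)C=C(O[Si](C)(C)C)CC(CC2(CCCCC)OCCO2)=C1C(=O)OCc1ccccc1
F2 | step 15 | benzyl 2-methoxy-6-[(2-pentyl-1,3-dioxolan-2-yl)methyl]-4-(trimethylsilyloxy)benzoate | CCCCCC1(Cc2cc(O[Si](C)(C)C)cc(OC)c2C(=O)OCc2ccccc2)OCCO1
F3 | step 15 | benzyl 4-hydroxy-2-methoxy-6-[(2-pentyl-1,3-dioxolan-2-yl)methyl]benzoate | CCCCCC1(Cc2cc(O)cc(OC)c2C(=O)OCc2ccccc2)OCCO1
F4 | step 10 | 2-(benzyloxy)-4-methoxy-6-[(2-pentyl-1,3-dioxolan-2-yl)methyl]benzoyl chloride | CCCCCC1(Cc2cc(OC)cc(OCc3ccccc3)c2C(=O)Cl)OCCO1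
F5 | step 16 | 4-{[2-hydroxy-4-methoxy-6-[(2-pentyl-1,3-dioxolan-2-yl)methyl]benzoyl]oxy}-2-methoxy-6-[(2-pentyl-1,3-dioxolan-2-yl)methyl]benzoic acid | CCCCCC1(Cc2cc(OC)cc(O)c2C(=O)Oc2cc(CC3(CCCCC)OCCO3)c(C(=O)O)c(OC)c2)OCCO1
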